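The earlier runs and the new flask come from a simulation on assumed constants, and the scatter is random.

Late in each earlier run, part of the substrate charged was missing. At the last reading of Monday's run the gap W, the charge less substrate A, mono adduct M and double product D, stood at 26.9%.

| setting | Monday's | Sunday's | Thursday's | flask |
|---|---|---|---|---|
| substrate | 0.80 M | 0.80 M | 1.2 M | 0.80 M |
| reagent | 0.42 M | 0.63 M | 0.84 M | 0.840 M |
| remark | run made earlier | run made earlier | run made earlier |  |
| time |  |  |  | 3.0 min |

| run | time / min | substrate / % | mono adduct / % | double product / % |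
|---|---|---|---|---|
| Monday's | 0.250 | 92.2 | 4.1 | 0 |
| Monday's | 0.667 | 81.6 | 8.8 | 0 |
| Monday's | 1.33 | 69.4 | 16.0 | 1.1 |
| Monday's | 2.00 | 58.2 | 20.6 | 1.9 |
| Monday's | 3.00 | 50.5 | 25.4 | 2.2 |
| Monday's | 4.00 | 42.6 | 28.2 | 2.3 |
| Sunday's | 0.250 | 90.2 | 5.7 | 0 |
| Sunday's | 0.667 | 77.7 | 13.6 | 0.6 |
| Sunday's | 1.33 | 63.4 | 23.0 | 0.6 |
| Sunday's | 2.00 | 52.0 | 28.0 | 1.6 |
| Sunday's | 3.00 | 41.3 | 34.6 | 2.6 |
| Sunday's | 4.00 | 34.0 | 38.0 | 4.7 |
| Thursday's | 0.333 | 83.2 | 10.0 | 0.2 |
| Thursday's | 0.833 | 66.0 | 19.4 | 0.6 |
| Thursday's | 1.50 | 51.8 | 28.9 | 2.0 |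
| Thursday's | 2.50 | 38.8 | 34.4 | 3.9 |
| Thursday's | 4.00 | 27.7 | 38.5 | 5.4 |

(readings scatter by 0.5 percentage points)



- amount of substrate at 3.0 min, in percent of the substrate charged
- amount of mono adduct at 3.0 min, in percent of the substrate charged
- amount of double product at 3.0 min, in percent of the substrate charged

I assumed a second path taking substrate at a rate in A², beside the path to M and D at a rate in A times reagent B. Dividing one rate by the other, time drops out:

(M + D) / W = σ · B / A, with B / A taken at the charge

The last readings give σ = 2.16, 2.33 and 2.21 for Monday's, Sunday's and Thursday's runs. I took the mean, 2.23, as my selectivity factor.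

Reagent should raise the ratio in step. From 0.42 M in Monday's run to 0.63 M in Sunday's, at the same substrate charge, it went from 1.13 to 1.83.

Substrate should lower it, but Thursday's run differs from those two in both charges. With 1.2 M of substrate and 0.84 M of reagent, it read 1.55.

Time should leave it alone. Monday's run read 1.17 at 2.00 min.

For the flask:

(M + D) / W = 2.34, so M and D take 70.1% of the substrate used

Reagent goes up by equal steps from Monday's run through Sunday's to the flask, so I applied one more equal factor to substrate at 3.00 min:

A = 33.8%, M + D = 46.4%

The share of D in M + D in Thursday's run at 2.50 min, with the same reagent charge but a different substrate charge, gave D = 4.73% and M = 41.7%.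

The forecast, expecting “a hidden parallel loss of substrate”, gave 36.5% substrate, 41.8% mono adduct and 4.4% double product, higher in substrate than my reckoning.

The flask gave 35.1% substrate, 41.9% mono adduct and 5.10% double product.

    reagent + mono adduct → double product (k = 0.00190 M⁻¹ s⁻¹)
    substrate + reagent → mono adduct (k = 0.00730 M⁻¹ s⁻¹)
    2 substrate → self-condensation product (k = 0.00170 M⁻¹ s⁻¹)

The flask's gap at 3.00 min was self-condensation product, each counting as two substrate, at 18.0% of the charge. The flask's ratio was 2.61, above my 2.34, and its reagent over substrate had reached 1.51. The neighbour charged with 0.34 M of reagent reckons at 0.948. At 3.00 min it held 52.4% substrate, 21.2% mono adduct, 0.928% double product and 25.5% self-condensation product, a ratio of 0.868.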